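**Retrosynthetic overview**
1. Target 31 ⇐ hexa-TBS trans-lactone 30 ⇐ (C3 epimerisation, lactonisation, imide reduction) 2,3-dibenzylsuccinic imide/amide 27.
2. Key disconnection: the lactone C3–C4 bond, which joins the α-carbons of two 3-arylpropanoyl units. An α-carbonyl cation (enolonium) equivalent made from amide 17 is paired with the chiral imide enolate of 23.
3. 17 and 23 ⇐ one common bromodiol 12, by Heck chain extension, hydrogenation and silylation. For 17 the same anti-diol is closed with acid to the trans-dihydrobenzofuran.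
4. 12 ⇐ auxiliary-controlled anti-aldol of arylacetyl imide 8 with O-benzylvanillin 9. 8 ⇐ 5-bromo-o-vanillin 1 by one-carbon homologation.
5. Ring order: all four arenes are bought, the dihydrobenzofuran ring forms in step 8, and the butyrolactone ring forms last, in step 15.

Assumption: the SMILES is taken literally, that is (3S,4S)-trans lactone, (2R,3S)-trans dihydrobenzofuran and (1S,2S)-anti 1,3-diol unit.

Abbreviations:
- Bn = benzyl, TMS = trimethylsilyl, TBS = tert-butyldimethylsilyl, Tf = trifluoromethanesulfonyl.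
- ArA = (2R,3S)-2-(4-TBSO-3-methoxyphenyl)-3-(TBSOCH2)-7-methoxy-2,3-dihydro-1-benzofuran-5-yl.
- ArB = 4-TBSO-3-methoxy-5-[(1S,2S)-1,3-bis(TBSO)-1-(4-TBSO-3-methoxyphenyl)propan-2-yl]phenyl.

**Step 1**
Reactants: 1 5-bromo-2-hydroxy-3-methoxybenzaldehyde
Product: 2 2-(benzyloxy)-5-bromo-3-methoxybenzaldehyde
Conditions: BnBr, K2CO3, DMF, 60 °C
Reagents that add atoms: benzyl bromide, BrCc1ccccc1
Why: Williamson ether synthesis; the acidic phenol is alkylated cleanly, and the benzyl ether survives every basic step until the hydrogenolysis that later removes it together with the alkene.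

**Step 2**
Reactants: 2 2-(benzyloxy)-5-bromo-3-methoxybenzaldehyde
Product: 4 2-[2-(benzyloxy)-5-bromo-3-methoxyphenyl]acetonitrile, via N-(1-tosylvinyl)formamide adduct 3 (not isolated)
Conditions: TosMIC, KOt-Bu, DME, −35 °C; then MeOH, reflux, 30 min
Reagents that add atoms: tosylmethyl isocyanide (TosMIC), Cc1ccc(cc1)S(=O)(=O)C[N+]#[C-]
Why: van Leusen reductive cyanation; the TosMIC anion adds to the non-enolisable aldehyde, the oxazoline opens to 3, and methanolysis expels methyl formate and sulfinate, so the extra carbon is added in one operation without touching ArBr or OBn.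

**Step 3**
Reactants: 4 2-[2-(benzyloxy)-5-bromo-3-methoxyphenyl]acetonitrile
Product: 5 2-[2-(benzyloxy)-5-bromo-3-methoxyphenyl]acetic acid
Conditions: NaOH, EtOH/H2O, reflux; then aq. HCl
Reagents that add atoms: water, O; sodium hydroxide, [Na+].[OH-]
Why: Base hydrolysis of a nitrile; the aryl bromide, methyl ether and benzyl ether are inert to aqueous hydroxide.

**Step 4**
Reactants: 5 2-[2-(benzyloxy)-5-bromo-3-methoxyphenyl]acetic acid; 6 (S)-4-benzyl-1,3-oxazolidin-2-one
Product: 8 (S)-4-benzyl-3-{2-[2-(benzyloxy)-5-bromo-3-methoxyphenyl]acetyl}-1,3-oxazolidin-2-one, via mixed pivalic anhydride 7 (not isolated)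
Conditions: PivCl, Et3N, THF, −20 °C; then 6, LiCl, −20 °C → rt
Reagents that add atoms: pivaloyl chloride, CC(C)(C)C(=O)Cl (pivaloyl group only in 7)
Why: Mixed-anhydride N-acylation of an Evans oxazolidinone under LiCl/Et3N conditions, which avoids strong base on the acidic arylacetyl unit; the auxiliary stereocentre is bought.

**Step 5**
Reactants: 8 arylacetyl imide; 9 4-(benzyloxy)-3-methoxybenzaldehyde
Product: 10 (S)-4-benzyl-3-[(2R,3S)-2-[2-(benzyloxy)-5-bromo-3-methoxyphenyl]-3-[4-(benzyloxy)-3-methoxyphenyl]-3-(trimethylsilyloxy)propanoyl]-1,3-oxazolidin-2-one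
Conditions: MgCl2 (20 mol %), Et3N, TMSCl, EtOAc, rt, 24 h
Reagents that add atoms: chlorotrimethylsilane, C[Si](C)(C)Cl
Why: Evans magnesium-halide-catalysed direct anti-aldol; soft enolisation gives the Mg-chelated Z-enolate, the aldehyde adds to the face away from the auxiliary benzyl group (the alkylation face, giving 2R) through a boat-like transition state that sets the anti 3S carbinol, and TMSCl traps the aldolate so that retro-aldol and epimerisation are shut off.

**Step 6**
Reactants: 10 TMS-protected anti-aldol imide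
Product: 12 (1S,2S)-2-[2-(benzyloxy)-5-bromo-3-methoxyphenyl]-1-[4-(benzyloxy)-3-methoxyphenyl]propane-1,3-diol, via TMS-ether alcohol 11 (not isolated)
Conditions: LiBH4, H2O (1 equiv), Et2O/THF, 0 °C; then K2CO3 (cat.), MeOH, rt
Reagents that add atoms: none
Why: Reductive cleavage of the N-acyl oxazolidinone at the exocyclic carbonyl, then methanolysis of the labile TMS ether; no stereocentre is touched (the descriptors become 1S,2S only through a priority change) and ArBr and OBn are inert.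

**Step 7**
Reactants: 12 bromodiol; 13 N,N-dimethylacrylamide
Product: 14 (E)-3-{4-(benzyloxy)-3-[(1S,2S)-1-[4-(benzyloxy)-3-methoxyphenyl]-1,3-dihydroxypropan-2-yl]-5-methoxyphenyl}-N,N-dimethylprop-2-enamide
Conditions: Pd(OAc)2 (5 mol %), P(o-tol)3 (12 mol %), Et3N, DMF, 100 °C
Reagents that add atoms: none
Why: Mizoroki–Heck reaction at the unhindered aryl bromide; free alcohols are tolerated and the acrylamide couples at its terminal carbon to give the E-alkene.

**Step 8**
Reactants: 14 E-cinnamamide diol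
Product: 16 3-[(2R,3S)-2-(4-hydroxy-3-methoxyphenyl)-3-(hydroxymethyl)-7-methoxy-2,3-dihydro-1-benzofuran-5-yl]-N,N-dimethylpropanamide, via debenzylated tetraol amide 15 (not isolated)
Conditions: H2 (1 atm), Pd/C, EtOAc/THF, rt; filter; then TFA (20 mol %), CH2Cl2, 0 °C
Reagents that add atoms: none
Why: Neutral hydrogenation saturates the alkene and cleaves both aryl benzyl ethers but leaves the benzylic alcohol; acid then ionises the p-hydroxybenzylic alcohol to a quinone methide that the ortho phenol captures (5-exo cyclisation), the fixed 3S centre placing the aryl group trans (2R) under thermodynamic control.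

**Step 9**
Reactants: 16 dihydrobenzofuran amide
Product: 17 3-(ArA)-N,N-dimethylpropanamide (bis-TBS ether of 16)
Conditions: TBSCl, imidazole, DMF, rt
Reagents that add atoms: tert-butyldimethylsilyl chloride, CC(C)(C)[Si](C)(C)Cl
Why: Standard imidazole-promoted silylation of the phenol and the primary alcohol, needed because free OH groups would be triflated in step 14.

**Step 10**
Reactants: 18 (R)-4-benzyl-1,3-oxazolidin-2-one; 19 acryloyl chloride
Product: 20 (R)-3-acryloyl-4-benzyl-1,3-oxazolidin-2-one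
Conditions: Et3N, LiCl, THF, BHT (trace), −20 °C → rt
Reagents that add atoms: none
Why: N-acylation of the oxazolidinone under mild LiCl/Et3N conditions, which avoids the anionic polymerisation seen with lithiated auxiliary.

**Step 11**
Reactants: 12 bromodiol; 20 (R)-3-acryloyl-4-benzyl-1,3-oxazolidin-2-one
Product: 21 (R)-4-benzyl-3-[(E)-3-{4-(benzyloxy)-3-[(1S,2S)-1-[4-(benzyloxy)-3-methoxyphenyl]-1,3-dihydroxypropan-2-yl]-5-methoxyphenyl}prop-2-enoyl]-1,3-oxazolidin-2-one
Conditions: Pd2(dba)3 (2 mol %), [HP(t-Bu)3]BF4 (8 mol %), Cy2NMe, dioxane, 70 °C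
Reagents that add atoms: none
Why: Mizoroki–Heck reaction with a bulky electron-rich phosphine and a hindered amine base, so the electron-rich bromide couples at a temperature at which the imide is not attacked.

**Step 12**
Reactants: 21 E-enoyl imide
Product: 22 (R)-4-benzyl-3-(3-{3-[(1S,2S)-1,3-dihydroxy-1-(4-hydroxy-3-methoxyphenyl)propan-2-yl]-4-hydroxy-5-methoxyphenyl}propanoyl)-1,3-oxazolidin-2-one
Conditions: H2 (1 atm), Pd/C, EtOAc/THF, rt
Reagents that add atoms: none
Why: Catalytic hydrogenation and O-benzyl hydrogenolysis under strictly neutral conditions, so the benzylic alcohol neither hydrogenolyses nor cyclises; the C-benzyl group of the auxiliary is inert.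

**Step 13**
Reactants: 22 tetraol imide
Product: 23 (R)-4-benzyl-3-[3-(ArB)propanoyl]-1,3-oxazolidin-2-one (tetra-TBS ether of 22)
Conditions: TBSOTf (5 equiv), 2,6-lutidine (8 equiv), CH2Cl2, −78 → 0 °C
Reagents that add atoms: tert-butyldimethylsilyl triflate, CC(C)(C)[Si](C)(C)OS(=O)(=O)C(F)(F)F
Why: Silyl triflate silylation covers even the hindered phenol and the secondary benzylic alcohol, while excess lutidine keeps the medium non-acidic so the diol unit stays open.

**Step 14 (key step)**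
Reactants: 17 3-(ArA)-N,N-dimethylpropanamide; 23 (R)-4-benzyl-3-[3-(ArB)propanoyl]-1,3-oxazolidin-2-one
Product: 27 (3S)-4-[(R)-4-benzyl-2-oxo-1,3-oxazolidin-3-yl]-2-(ArA-methyl)-3-(ArB-methyl)-N,N-dimethyl-4-oxobutanamide (C2 epimers), via keteniminium triflate 24 (not isolated), via enolonium triflate 25 (not isolated), via sodium Z-enolate 26 (not isolated)
Conditions: 17, Tf2O (1.1 equiv), 2-iodopyridine (2.2 equiv), CH2Cl2, 0 °C, 15 min; 2,6-lutidine N-oxide (1.1 equiv), 0 → −78 °C; then 26 [from 23 (2.2 equiv), NaN(SiMe3)2, THF, −78 °C], −78 → −20 °C; excess 23 recovered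
Reagents that add atoms: 2,6-lutidine N-oxide, Cc1cccc(C)[n+]1[O-] (its oxygen becomes the amide carbonyl oxygen of 27); triflic anhydride, O=S(=O)(OS(=O)(=O)C(F)(F)F)C(F)(F)F (triflate only in 24 and 25); NaN(SiMe3)2, [Na+].C[Si](C)(C)[N-][Si](C)(C)C (sodium only in 26)
Why: Proposed new method: O-triflation of the tertiary amide and loss of an α-proton give keteniminium 24, and the N-oxide oxygen adds to its central carbon; in the resulting N-(enoloxy)pyridinium 25 the former enolate carbon is electrophilic because attack there breaks the weak N–O bond and regenerates the amide C=O, so the normally nucleophilic α-carbon of 17 can bond to the normally nucleophilic α-carbon of 26; the sodium-chelated Z-enolate is attacked on the face away from the (R)-benzyl group, as in Evans alkylations, which sets the future lactone C4 as S, while the other new centre forms as a mixture that step 16 corrects; the closest known reaction type is the cross-enolate coupling of triflic anhydride/N-oxide-activated tertiary amides with simple preformed enolates to give 1,4-dicarbonyls, and what is new here is the chiral imide enolate and the size and electron-rich arenes of both partners.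

**Step 15**
Reactants: 27 succinic imide/amide
Product: 29 (4S)-3-(ArA-methyl)-4-(ArB-methyl)oxolan-2-one (C3 epimers), via hydroxy amide 28 (not isolated)
Conditions: LiBH4, H2O (1 equiv), THF/Et2O, 0 °C; work-up; then AcOH/toluene (1:4), 80 °C
Reagents that add atoms: none
Why: Chemoselective LiBH4 reduction of the imide (the tertiary amide is inert) releases the auxiliary, and the γ-hydroxy amide then lactonises by intramolecular acyl substitution, helped by five-ring formation and the vicinal substituents; C4 keeps its S configuration because it is no longer next to a carbonyl.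

**Step 16**
Reactants: 29 lactone epimers
Product: 31 CNP0199264.1, via trans-lactone 30 (not isolated)
Conditions: DBU (1 equiv), THF, 40 °C, 12 h; then TBAF/AcOH (1:1, 9 equiv), 0 °C → rt
Reagents that add atoms: none
Why: Base epimerisation at the only acidic stereocentre (lactone C3) funnels both epimers to the thermodynamically preferred trans (3S,4S) lactone, and buffered fluoride desilylation then removes all six TBS groups without acid, so the open 1,3-diol unit cannot cyclise.

**Compound list**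
1 | 5-bromo-2-hydroxy-3-methoxybenzaldehyde (5-bromo-o-vanillin) | COc1cc(Br)cc(C=O)c1O | starting material
2 | 2-(benzyloxy)-5-bromo-3-methoxybenzaldehyde | COc1cc(Br)cc(C=O)c1OCc1ccccc1 | intermediate
3 | N-{2-[2-(benzyloxy)-5-bromo-3-methoxyphenyl]-1-(4-methylphenylsulfonyl)ethenyl}formamide (alkene geometry undefined) | COc1cc(Br)cc(C=C(NC=O)S(=O)(=O)c2ccc(C)cc2)c1OCc1ccccc1 | intermediate
4 | 2-[2-(benzyloxy)-5-bromo-3-methoxyphenyl]acetonitrile | COc1cc(Br)cc(CC#N)c1OCc1ccccc1 | intermediate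
5 | 2-[2-(benzyloxy)-5-bromo-3-methoxyphenyl]acetic acid | COc1cc(Br)cc(CC(=O)O)c1OCc1ccccc1 | intermediate
6 | (S)-4-benzyl-1,3-oxazolidin-2-one | O=C1N[C@@H](Cc2ccccc2)CO1 | starting material
7 | 2-[2-(benzyloxy)-5-bromo-3-methoxyphenyl]acetic pivalic anhydride | COc1cc(Br)cc(CC(=O)OC(=O)C(C)(C)C)c1OCc1ccccc1 | intermediate
8 | (S)-4-benzyl-3-{2-[2-(benzyloxy)-5-bromo-3-methoxyphenyl]acetyl}-1,3-oxazolidin-2-one | COc1cc(Br)cc(CC(=O)N2[C@@H](Cc3ccccc3)COC2=O)c1OCc1ccccc1 | intermediate
9 | 4-(benzyloxy)-3-methoxybenzaldehyde (O-benzylvanillin) | COc1cc(C=O)ccc1OCc1ccccc1 | starting material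
10 | (2R,3S)-anti-aldol imide, TMS ether, (S)-auxiliary | COc1cc([C@@H](O[Si](C)(C)C)[C@H](C(=O)N2[C@@H](Cc3ccccc3)COC2=O)c2cc(Br)cc(OC)c2OCc2ccccc2)ccc1OCc1ccccc1 | intermediate
11 | (2S,3S)-2-[2-(benzyloxy)-5-bromo-3-methoxyphenyl]-3-[4-(benzyloxy)-3-methoxyphenyl]-3-(trimethylsilyloxy)propan-1-ol | COc1cc([C@@H](O[Si](C)(C)C)[C@H](CO)c2cc(Br)cc(OC)c2OCc2ccccc2)ccc1OCc1ccccc1 | intermediate
12 | (1S,2S)-2-[2-(benzyloxy)-5-bromo-3-methoxyphenyl]-1-[4-(benzyloxy)-3-methoxyphenyl]propane-1,3-diol | COc1cc([C@@H](O)[C@H](CO)c2cc(Br)cc(OC)c2OCc2ccccc2)ccc1OCc1ccccc1 | intermediate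
13 | N,N-dimethylacrylamide | C=CC(=O)N(C)C | starting material
14 | E-cinnamamide of the (1S,2S)-diol, both phenols benzylated | COc1cc([C@@H](O)[C@H](CO)c2cc(/C=C/C(=O)N(C)C)cc(OC)c2OCc2ccccc2)ccc1OCc1ccccc1 | intermediate
15 | 3-{3-[(1S,2S)-1,3-dihydroxy-1-(4-hydroxy-3-methoxyphenyl)propan-2-yl]-4-hydroxy-5-methoxyphenyl}-N,N-dimethylpropanamide | COc1cc([C@@H](O)[C@H](CO)c2cc(CCC(=O)N(C)C)cc(OC)c2O)ccc1O | intermediate
16 | 3-[(2R,3S)-2-(4-hydroxy-3-methoxyphenyl)-3-(hydroxymethyl)-7-methoxy-2,3-dihydro-1-benzofuran-5-yl]-N,N-dimethylpropanamide | CN(C)C(=O)CCc1cc(OC)c2c(c1)[C@@H](CO)[C@H](c1ccc(O)c(OC)c1)O2 | intermediate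
17 | 3-(ArA)-N,N-dimethylpropanamide (bis-TBS ether of 16) | CN(C)C(=O)CCc1cc(OC)c2c(c1)[C@@H](CO[Si](C)(C)C(C)(C)C)[C@H](c1ccc(O[Si](C)(C)C(C)(C)C)c(OC)c1)O2 | intermediate
18 | (R)-4-benzyl-1,3-oxazolidin-2-one | O=C1N[C@H](Cc2ccccc2)CO1 | starting material
19 | acryloyl chloride | C=CC(=O)Cl | starting material
20 | (R)-3-acryloyl-4-benzyl-1,3-oxazolidin-2-one | C=CC(=O)N1[C@H](Cc2ccccc2)COC1=O | intermediate
21 | E-enoyl imide of the (1S,2S)-diol, both phenols benzylated, (R)-auxiliary | COc1cc([C@@H](O)[C@H](CO)c2cc(/C=C/C(=O)N3[C@H](Cc4ccccc4)COC3=O)cc(OC)c2OCc2ccccc2)ccc1OCc1ccccc1 | intermediate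
22 | saturated tetraol imide, (R)-auxiliary | COc1cc([C@@H](O)[C@H](CO)c2cc(CCC(=O)N3[C@H](Cc4ccccc4)COC3=O)cc(OC)c2O)ccc1O | intermediate
23 | (R)-4-benzyl-3-[3-(ArB)propanoyl]-1,3-oxazolidin-2-one | COc1cc([C@@H](O[Si](C)(C)C(C)(C)C)[C@H](CO[Si](C)(C)C(C)(C)C)c2cc(CCC(=O)N3[C@H](Cc4ccccc4)COC3=O)cc(OC)c2O[Si](C)(C)C(C)(C)C)ccc1O[Si](C)(C)C(C)(C)C | intermediate
24 | N,N-dimethyl keteniminium triflate of 17 | C[N+](C)=C=CCc1cc(OC)c2c(c1)[C@@H](CO[Si](C)(C)C(C)(C)C)[C@H](c1ccc(O[Si](C)(C)C(C)(C)C)c(OC)c1)O2.[O-]S(=O)(=O)C(F)(F)F | intermediate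
25 | 1-{[3-(ArA)-1-(dimethylamino)prop-1-en-1-yl]oxy}-2,6-dimethylpyridinium triflate (enolonium equivalent) | CN(C)C(=CCc1cc(OC)c2c(c1)[C@@H](CO[Si](C)(C)C(C)(C)C)[C@H](c1ccc(O[Si](C)(C)C(C)(C)C)c(OC)c1)O2)O[n+]1c(C)cccc1C.[O-]S(=O)(=O)C(F)(F)F | intermediate
26 | sodium Z-enolate of 23 | [Na+].COc1cc([C@@H](O[Si](C)(C)C(C)(C)C)[C@H](CO[Si](C)(C)C(C)(C)C)c2cc(C\C=C(/[O-])N3[C@H](Cc4ccccc4)COC3=O)cc(OC)c2O[Si](C)(C)C(C)(C)C)ccc1O[Si](C)(C)C(C)(C)C | intermediate
27 | (3S)-4-[(R)-4-benzyl-2-oxo-1,3-oxazolidin-3-yl]-2-(ArA-methyl)-3-(ArB-methyl)-N,N-dimethyl-4-oxobutanamide (C2 epimers) | COc1cc([C@@H](O[Si](C)(C)C(C)(C)C)[C@H](CO[Si](C)(C)C(C)(C)C)c2cc(C[C@H](C(=O)N3[C@H](Cc4ccccc4)COC3=O)C(Cc3cc(OC)c4c(c3)[C@@H](CO[Si](C)(C)C(C)(C)C)[C@H](c3ccc(O[Si](C)(C)C(C)(C)C)c(OC)c3)O4)C(=O)N(C)C)cc(OC)c2O[Si](C)(C)C(C)(C)C)ccc1O[Si](C)(C)C(C)(C)C | intermediate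
28 | (3S)-2-(ArA-methyl)-3-(ArB-methyl)-4-hydroxy-N,N-dimethylbutanamide (C2 epimers) | COc1cc([C@@H](O[Si](C)(C)C(C)(C)C)[C@H](CO[Si](C)(C)C(C)(C)C)c2cc(C[C@H](CO)C(Cc3cc(OC)c4c(c3)[C@@H](CO[Si](C)(C)C(C)(C)C)[C@H](c3ccc(O[Si](C)(C)C(C)(C)C)c(OC)c3)O4)C(=O)N(C)C)cc(OC)c2O[Si](C)(C)C(C)(C)C)ccc1O[Si](C)(C)C(C)(C)C | intermediate
29 | (4S)-3-(ArA-methyl)-4-(ArB-methyl)oxolan-2-one (C3 epimers) | COc1cc([C@@H](O[Si](C)(C)C(C)(C)C)[C@H](CO[Si](C)(C)C(C)(C)C)c2cc(C[C@@H]3COC(=O)C3Cc3cc(OC)c4c(c3)[C@@H](CO[Si](C)(C)C(C)(C)C)[C@H](c3ccc(O[Si](C)(C)C(C)(C)C)c(OC)c3)O4)cc(OC)c2O[Si](C)(C)C(C)(C)C)ccc1O[Si](C)(C)C(C)(C)C | intermediate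
30 | (3S,4S)-3-(ArA-methyl)-4-(ArB-methyl)oxolan-2-one | COc1cc([C@@H](O[Si](C)(C)C(C)(C)C)[C@H](CO[Si](C)(C)C(C)(C)C)c2cc(C[C@@H]3COC(=O)[C@H]3Cc3cc(OC)c4c(c3)[C@@H](CO[Si](C)(C)C(C)(C)C)[C@H](c3ccc(O[Si](C)(C)C(C)(C)C)c(OC)c3)O4)cc(OC)c2O[Si](C)(C)C(C)(C)C)ccc1O[Si](C)(C)C(C)(C)C | intermediate
31 | (3S,4S)-3-{[(2R,3S)-2-(4-hydroxy-3-methoxyphenyl)-3-(hydroxymethyl)-7-methoxy-2,3-dihydro-1-benzofuran-5-yl]methyl}-4-({3-[(1S,2S)-1,3-dihydroxy-1-(4-hydroxy-3-methoxyphenyl)propan-2-yl]-4-hydroxy-5-methoxyphenyl}methyl)oxolan-2-one (CNP0199264.1) | COc1cc([C@@H](O)[C@H](CO)c2cc(C[C@@H]3COC(=O)[C@H]3Cc3cc(OC)c4c(c3)[C@@H](CO)[C@H](c3ccc(O)c(OC)c3)O4)cc(OC)c2O)ccc1O | target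

**Total step count:** 16. **Longest linear sequence:** 12 (steps 1–6, 11–13, 14–16).

**Three steps most likely to fail**

1. **Step 14.** Three things can go wrong.
   - The activated 3-arylpropanamide carries an arene para-activated by OMe and by the ring oxygen. It can close to an indanone iminium, or take part through a phenonium ion and cause aryl migration.
   - The acid salt in the flask quenches one equivalent of enolate.
   - The imide enolate is bulky and breaks down above about −20 °C.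

   The fallback sets out from 17 and 23 and comes back at 27. Both carbonyl compounds are deprotonated together with LiN(i-Pr)2 in THF at −78 °C. The mixed enolates are then oxidised with Cu(2-ethylhexanoate)2 (divalent copper, a one-electron oxidant). This is an oxidative enolate heterocoupling, which forms the same bond through an α-carbonyl radical instead of an α-carbonyl cation. The auxiliary again sets the imide α-centre, and the homodimers are removed by chromatography. It makes no compound outside the list (none F0).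

2. **Step 5.** Arylacetyl imides lie outside the usual propionate scope of the magnesium-catalysed anti-aldol. The anti:syn ratio is untested, and the acidic α-aryl centre could epimerise.

   The fallback sets out from 5 (with 9) and comes back at 12.
   - Acid 5 is doubly deprotonated with i-PrMgCl (2.1 equiv, THF). The magnesium enediolate is added to 9 (Ivanov reaction, chair Zimmerman–Traxler transition state, anti-selective) to give the racemic anti-hydroxy acid F1.
   - F1 is crystallised with 1-phenylethylamine of the appropriate hand to give the less soluble diastereomeric ammonium salt F2.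
   - Acidification frees the (2R,3S)-hydroxy acid F3.
   - BH3·SMe2 in THF reduces the carboxylic acid of F3 to give 12.

3. **Step 15.** The imide carbonyl of 27 is flanked by two branched carbons, so hydride may open the oxazolidinone ring (endocyclic cleavage) instead of releasing it.

   The fallback sets out from 27 and comes back at 28. LiSEt (from EtSH and n-BuLi, THF, 0 °C) attacks only the exocyclic carbonyl and gives the S-ethyl thioester F4. This far less hindered and more electrophilic thioester is reduced with LiBH4 at 0 °C to hydroxy amide 28, which is lactonised as in the main route.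

**Further compounds**
F0 | step 14 | none | none
F1 | step 5 | racemic anti-2-[2-(benzyloxy)-5-bromo-3-methoxyphenyl]-3-[4-(benzyloxy)-3-methoxyphenyl]-3-hydroxypropanoic acid (1:1 mixture of both enantiomers) | COc1cc([C@@H](O)[C@H](C(=O)O)c2cc(Br)cc(OC)c2OCc2ccccc2)ccc1OCc1ccccc1.COc1cc([C@H](O)[C@@H](C(=O)O)c2cc(Br)cc(OC)c2OCc2ccccc2)ccc1OCc1ccccc1
F2 | step 5 | 1-phenylethylammonium (2R,3S)-2-[2-(benzyloxy)-5-bromo-3-methoxyphenyl]-3-[4-(benzyloxy)-3-methoxyphenyl]-3-hydroxypropanoate (one enantiomer of the amine, its stereochemistry not shown) | COc1cc([C@@H](O)[C@H](C(=O)[O-])c2cc(Br)cc(OC)c2OCc2ccccc2)ccc1OCc1ccccc1.CC([NH3+])c1ccccc1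
F3 | step 5 | (2R,3S)-2-[2-(benzyloxy)-5-bromo-3-methoxyphenyl]-3-[4-(benzyloxy)-3-methoxyphenyl]-3-hydroxypropanoic acid | COc1cc([C@@H](O)[C@H](C(=O)O)c2cc(Br)cc(OC)c2OCc2ccccc2)ccc1OCc1ccccc1
F4 | step 15 | S-ethyl (2S)-3-(ArA-methyl)-2-(ArB-methyl)-4-(dimethylamino)-4-oxobutanethioate (C3 epimers) | COc1cc([C@@H](O[Si](C)(C)C(C)(C)C)[C@H](CO[Si](C)(C)C(C)(C)C)c2cc(C[C@H](C(=O)SCC)C(Cc3cc(OC)c4c(c3)[C@@H](CO[Si](C)(C)C(C)(C)C)[C@H](c3ccc(O[Si](C)(C)C(C)(C)C)c(OC)c3)O4)C(=O)N(C)C)cc(OC)c2O[Si](C)(C)C(C)(C)C)ccc1O[Si](C)(C)C(C)(C)C
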